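Ring B carries identical prenyl groups on the adjacent carbons C2' and C3', so both aryl–CH2 bonds are disconnected at once to a C2'–C3' aryne; because the two groups are the same, the sense of addition across the triple bond is irrelevant. One palladium-catalysed operation joins the aryne, prenyl chloride and a prenylstannane. The precursor is a 2-silylaryl triflate bearing the future C2 carbon as a dioxolane on C1' and the C4'/C5' catechol as MOM ethers. The chroman (rings A and C) is then built from the unmasked aldehyde by vinyl addition, redox-relay Heck arylation, CBS reduction, which sets C2 as R, and copper-catalysed aryl ether closure.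

Key step: step 5

Remark on the chemistry: ring B is numbered C1'–C6' with C1' bonded to C2 of the chroman; tributyl(3-methylbut-2-enyl)stannane is taken as a purchasable reagent; all three phenols travel as MOM ethers because these survive butyllithium, fluoride and Grignard reagents and can leave together in the last step.

Step 1
Reactants: 1 2,4,5-trihydroxybenzaldehyde
Product: 2 2-hydroxy-4,5-bis(methoxymethoxy)benzaldehyde
Conditions: MOMCl (2.1 equiv), i-Pr2NEt (2.5 equiv), DMF, 0 °C, Ar
Reagents that add atoms: chloromethyl methyl ether, COCCl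
Why: O-alkylation (MOM protection) in which the 2-hydroxyl, held in a hydrogen bond to the formyl group, is the least nucleophilic, so two equivalents of MOMCl should cap only the 4- and 5-hydroxyls.

Step 2
Reactants: 2 2-hydroxy-4,5-bis(methoxymethoxy)benzaldehyde
Product: 3 3-bromo-2-hydroxy-4,5-bis(methoxymethoxy)benzaldehyde
Conditions: NBS (1.05 equiv), i-Pr2NH (10 mol%), CH2Cl2, 0 °C
Reagents that add atoms: N-bromosuccinimide, O=C1CCC(=O)N1Br
Why: Electrophilic aromatic bromination directed ortho to the free phenol: C3 is activated by two flanking oxygens and is meta to the formyl group, whereas C6 has one activating oxygen and an ortho formyl group, and the non-acidic NBS/amine protocol spares the MOM ethers.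

Step 3
Reactants: 3 3-bromo-2-hydroxy-4,5-bis(methoxymethoxy)benzaldehyde
Product: 4 2-bromo-6-(1,3-dioxolan-2-yl)-3,4-bis(methoxymethoxy)phenol
Conditions: HOCH2CH2OH, HC(OEt)3, p-TsOH·H2O (2 mol%), CH2Cl2, rt; then Et3N
Reagents that add atoms: ethylene glycol, OCCO
Why: Acid-catalysed acetalisation driven by the orthoformate as water scavenger; the aryl-stabilised oxocarbenium ion at the formyl carbon forms far more easily than the one needed to cleave an aryl MOM ether, so a trace of acid at room temperature should exchange only the aldehyde.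

Step 4
Reactants: 4 2-bromo-6-(1,3-dioxolan-2-yl)-3,4-bis(methoxymethoxy)phenol
Product: 8 6-(1,3-dioxolan-2-yl)-3,4-bis(methoxymethoxy)-2-(trimethylsilyl)phenyl trifluoromethanesulfonate, via aryl trimethylsilyl ether 5 (not isolated), via aryllithium 6 (not isolated), via lithium silylphenolate 7 (not isolated)
Conditions: HMDS, THF, reflux, evaporate; n-BuLi, THF, −78 °C; Tf2O, −78 °C to rt
Reagents that add atoms: hexamethyldisilazane, C[Si](C)(C)N[Si](C)(C)C; trifluoromethanesulfonic anhydride, O=S(=O)(OS(=O)(=O)C(F)(F)F)C(F)(F)F
Why: O-silylation, bromine–lithium exchange and retro-Brook rearrangement (anionic 1,3 oxygen-to-carbon silyl shift from 6 to 7) followed by O-triflation, the standard entry to 2-silylaryl triflates from 2-bromophenols, with exchange at −78 °C outpacing attack on the acetal or ortho-lithiation.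

Step 5
Reactants: 8 6-(1,3-dioxolan-2-yl)-3,4-bis(methoxymethoxy)-2-(trimethylsilyl)phenyl trifluoromethanesulfonate; 9 1-chloro-3-methylbut-2-ene (prenyl chloride); 10 tributyl(3-methylbut-2-enyl)stannane
Product: 12 2-[4,5-bis(methoxymethoxy)-2,3-bis(3-methylbut-2-enyl)phenyl]-1,3-dioxolane, via aryne 11 (not isolated)
Conditions: Pd2(dba)3 (2.5 mol%), dppb (5 mol%), CsF (3 equiv), MeCN, 40 °C
Reagents that add atoms: none
Why: Proposed new method: fluoride attacks silicon in 8 and triflate leaves, which releases aryne 11 with its triple bond between C2' and C3'. Zerovalent palladium adds prenyl chloride oxidatively, the stannane transfers the second prenyl group, and the resulting bis(prenyl)palladium complex, divalent at the metal, carbopalladates the strained triple bond through a CH2-bound prenyl ligand and then forms the second aryl–CH2 bond by reductive elimination. The closest known reaction is the bis-allylation of arynes with allyl chloride and allyltributylstannane under the same Pd2(dba)3/dppb catalyst; new here are two γ,γ-dimethylallyl partners and an aryne flanked on both sides. No ring is closed and no stereocenter is formed. The step needs linear (CH2) coupling at both allyl termini: a bond through CMe2 would place a quaternary carbon between two ortho substituents (the C1' acetal or the C4' OMOM group and the neighbouring prenyl-bearing carbon), so the primary terminus, also the preferred site of σ-bonding to palladium and of aryl–allyl reductive elimination, should win, and the wide-bite diphosphine supports this. Since the two groups are identical, the orientation of addition across C2'–C3' is of no consequence.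

Step 6
Reactants: 12 2-[4,5-bis(methoxymethoxy)-2,3-bis(3-methylbut-2-enyl)phenyl]-1,3-dioxolane
Product: 13 4,5-bis(methoxymethoxy)-2,3-bis(3-methylbut-2-enyl)benzaldehyde
Conditions: PPTS (20 mol%), acetone–H2O (10:1), rt
Reagents that add atoms: water, O
Why: Acetal hydrolysis: the electron-rich 2-aryl-1,3-dioxolane ionises under buffered acid much faster than the aryl MOM ethers, and the prenyl alkenes are not protonated by PPTS.

Step 7
Reactants: 13 4,5-bis(methoxymethoxy)-2,3-bis(3-methylbut-2-enyl)benzaldehyde; 14 vinylmagnesium bromide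
Product: 15 rac-1-[4,5-bis(methoxymethoxy)-2,3-bis(3-methylbut-2-enyl)phenyl]prop-2-en-1-ol
Conditions: CH2=CHMgBr, THF, −78 to 0 °C; then H2O
Reagents that add atoms: none
Why: Grignard 1,2-addition to the aldehyde gives the racemic allylic alcohol, whose stereocenter is erased in step 9, so no control is required.

Step 8
Reactants: 16 3-bromo-4-iodophenol
Product: 17 2-bromo-1-iodo-4-(methoxymethoxy)benzene
Conditions: MOMCl, i-Pr2NEt, CH2Cl2, 0 °C to rt
Reagents that add atoms: chloromethyl methyl ether, COCCl
Why: MOM protection (O-alkylation) masks the ring A hydroxyl so that it cannot compete in the base-mediated copper coupling of step 11.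

Step 9
Reactants: 15 rac-1-[4,5-bis(methoxymethoxy)-2,3-bis(3-methylbut-2-enyl)phenyl]prop-2-en-1-ol; 17 2-bromo-1-iodo-4-(methoxymethoxy)benzene
Product: 18 3-[2-bromo-4-(methoxymethoxy)phenyl]-1-[4,5-bis(methoxymethoxy)-2,3-bis(3-methylbut-2-enyl)phenyl]propan-1-one
Conditions: Pd(OAc)2 (5 mol%), Bu4NCl, NaHCO3, DMF, 50 °C
Reagents that add atoms: none
Why: Redox-relay Heck reaction of an allylic alcohol under ligand-free conditions: palladium inserts selectively into the C–I bond, the aryl group adds to the terminal alkene carbon, and β-hydride elimination from the carbinol carbon turns the alcohol into the saturated aryl ketone, while the C–Br bond and the trisubstituted prenyl alkenes stay untouched.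

Step 10
Reactants: 18 3-[2-bromo-4-(methoxymethoxy)phenyl]-1-[4,5-bis(methoxymethoxy)-2,3-bis(3-methylbut-2-enyl)phenyl]propan-1-one
Product: 19 (1R)-3-[2-bromo-4-(methoxymethoxy)phenyl]-1-[4,5-bis(methoxymethoxy)-2,3-bis(3-methylbut-2-enyl)phenyl]propan-1-ol
Conditions: (S)-2-methyl-CBS-oxazaborolidine (20 mol%), catecholborane, toluene, −78 to −40 °C; aq. NaOH work-up
Reagents that add atoms: none
Why: Corey–Bakshi–Shibata reduction in which the ortho-substituted aryl group is the large substituent, so the (S)-oxazaborolidine delivers hydride to the face that gives the (R)-carbinol (the sense known for acetophenone giving (R)-1-phenylethanol), and catecholborane at low temperature does not hydroborate the prenyl alkenes.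

Step 11
Reactants: 19 (1R)-3-[2-bromo-4-(methoxymethoxy)phenyl]-1-[4,5-bis(methoxymethoxy)-2,3-bis(3-methylbut-2-enyl)phenyl]propan-1-ol
Product: 20 (2R)-2-[4,5-bis(methoxymethoxy)-2,3-bis(3-methylbut-2-enyl)phenyl]-7-(methoxymethoxy)chroman
Conditions: CuI (10 mol%), 3,4,7,8-tetramethyl-1,10-phenanthroline (20 mol%), Cs2CO3, toluene, 110 °C
Reagents that add atoms: none
Why: Intramolecular Ullmann-type etherification with monovalent copper closes the six-membered ring C by forming only the aryl–oxygen bond to ring A, so the C–O bond at the stereocenter is never broken and C2 keeps the R configuration.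

Step 12
Reactants: 20 (2R)-2-[4,5-bis(methoxymethoxy)-2,3-bis(3-methylbut-2-enyl)phenyl]-7-(methoxymethoxy)chroman
Product: 21 (+)-(2R)-kazinol I, 5-[(2R)-7-hydroxychroman-2-yl]-3,4-bis(3-methylbut-2-enyl)benzene-1,2-diol
Conditions: HCl (3 M aq.), MeOH–THF, 40 °C, Ar
Reagents that add atoms: none
Why: Acid-catalysed solvolysis of the three aryl MOM acetals, run in dilute acid at mild temperature under argon so that the prenyl groups should not cyclise onto the freed phenols and the benzylic C2–O bond should not ionise.

Compound list
1 | 2,4,5-trihydroxybenzaldehyde | O=Cc1cc(O)c(O)cc1O | starting material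
2 | 2-hydroxy-4,5-bis(methoxymethoxy)benzaldehyde | COCOc1cc(O)c(C=O)cc1OCOC | intermediate
3 | 3-bromo-2-hydroxy-4,5-bis(methoxymethoxy)benzaldehyde | COCOc1cc(C=O)c(O)c(Br)c1OCOC | intermediate
4 | 2-bromo-6-(1,3-dioxolan-2-yl)-3,4-bis(methoxymethoxy)phenol | COCOc1cc(C2OCCO2)c(O)c(Br)c1OCOC | intermediate
5 | [2-bromo-6-(1,3-dioxolan-2-yl)-3,4-bis(methoxymethoxy)phenoxy]trimethylsilane | COCOc1cc(C2OCCO2)c(O[Si](C)(C)C)c(Br)c1OCOC | intermediate
6 | {3-(1,3-dioxolan-2-yl)-5,6-bis(methoxymethoxy)-2-[(trimethylsilyl)oxy]phenyl}lithium | COCOc1cc(C2OCCO2)c(O[Si](C)(C)C)c([Li])c1OCOC | intermediate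
7 | lithium 6-(1,3-dioxolan-2-yl)-3,4-bis(methoxymethoxy)-2-(trimethylsilyl)phenolate | [Li+].COCOc1cc(C2OCCO2)c([O-])c([Si](C)(C)C)c1OCOC | intermediate
8 | 6-(1,3-dioxolan-2-yl)-3,4-bis(methoxymethoxy)-2-(trimethylsilyl)phenyl trifluoromethanesulfonate | COCOc1cc(C2OCCO2)c(OS(=O)(=O)C(F)(F)F)c([Si](C)(C)C)c1OCOC | intermediate
9 | 1-chloro-3-methylbut-2-ene (prenyl chloride) | CC(C)=CCCl | starting material
10 | tributyl(3-methylbut-2-enyl)stannane | CCCC[Sn](CCCC)(CCCC)CC=C(C)C | starting material
11 | 2-[4,5-bis(methoxymethoxy)-2,3-didehydrophenyl]-1,3-dioxolane (C2'–C3' aryne) | COCOC1=C(OCOC)C#CC(C2OCCO2)=C1 | intermediate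
12 | 2-[4,5-bis(methoxymethoxy)-2,3-bis(3-methylbut-2-enyl)phenyl]-1,3-dioxolane | CC(C)=CCc1c(C2OCCO2)cc(OCOC)c(OCOC)c1CC=C(C)C | intermediate
13 | 4,5-bis(methoxymethoxy)-2,3-bis(3-methylbut-2-enyl)benzaldehyde | CC(C)=CCc1c(C=O)cc(OCOC)c(OCOC)c1CC=C(C)C | intermediate
14 | vinylmagnesium bromide | C=C[Mg]Br | starting material
15 | rac-1-[4,5-bis(methoxymethoxy)-2,3-bis(3-methylbut-2-enyl)phenyl]prop-2-en-1-ol | CC(C)=CCc1c(C(O)C=C)cc(OCOC)c(OCOC)c1CC=C(C)C | intermediate
16 | 3-bromo-4-iodophenol | Oc1ccc(I)c(Br)c1 | starting material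
17 | 2-bromo-1-iodo-4-(methoxymethoxy)benzene | COCOc1ccc(I)c(Br)c1 | intermediate
18 | 3-[2-bromo-4-(methoxymethoxy)phenyl]-1-[4,5-bis(methoxymethoxy)-2,3-bis(3-methylbut-2-enyl)phenyl]propan-1-one | CC(C)=CCc1c(C(=O)CCc2ccc(OCOC)cc2Br)cc(OCOC)c(OCOC)c1CC=C(C)C | intermediate
19 | (1R)-3-[2-bromo-4-(methoxymethoxy)phenyl]-1-[4,5-bis(methoxymethoxy)-2,3-bis(3-methylbut-2-enyl)phenyl]propan-1-ol | CC(C)=CCc1c([C@H](O)CCc2ccc(OCOC)cc2Br)cc(OCOC)c(OCOC)c1CC=C(C)C | intermediate
20 | (2R)-2-[4,5-bis(methoxymethoxy)-2,3-bis(3-methylbut-2-enyl)phenyl]-7-(methoxymethoxy)chroman | CC(C)=CCc1c([C@H]2CCc3ccc(OCOC)cc3O2)cc(OCOC)c(OCOC)c1CC=C(C)C | intermediate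
21 | (+)-(2R)-kazinol I | CC(C)=CCc1c([C@H]2CCc3ccc(O)cc3O2)cc(O)c(O)c1CC=C(C)C | target

Total step count: 12. Longest linear sequence: 11 steps (steps 1–7 and 9–12, from 2,4,5-trihydroxybenzaldehyde); step 8 is a one-step side branch.

Steps most likely to fail

Step 5. The coupling may run through the CMe2 terminus at one or both allyl units, or the aryne may be consumed by oligomerisation or ene reaction with the prenyl alkenes before palladium captures it. The fallback uses known chemistry and avoids the aryne. It sets out from phenol 4, which is triflated (Tf2O, pyridine, CH2Cl2, 0 °C) to 2-bromo-6-(1,3-dioxolan-2-yl)-3,4-bis(methoxymethoxy)phenyl trifluoromethanesulfonate F1. Prenyl chloride 9 is converted with Zn dust and LiCl in THF into prenylzinc chloride F2. A linear-selective Negishi coupling (Pd(OAc)2, CPhos, THF, 25–50 °C) then replaces first the bromide and then the triflate of F1 by prenyl groups. The sequence returns to the route at 12.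

Step 12. Protic acid may add the freed C4' hydroxyl across the neighbouring C3' prenyl alkene, or may open the benzylic C2–O bond and erode the configuration. The fallback sets out from 20 and exchanges the acetals for silyl groups under buffered aprotic conditions (TMSOTf, 2,2'-bipyridyl, CH2Cl2, 0 °C). This should give (2R)-2-[2,3-bis(3-methylbut-2-enyl)-4,5-bis(trimethylsilyloxy)phenyl]-7-(trimethylsilyloxy)chroman F3, which is hydrolysed with water at neutral pH. The sequence returns to the route at 21.

Step 3. The acid catalyst may strip MOM groups, the hydrogen-bonded aldehyde may acetalise incompletely, or the phenolic acetal may hydrolyse during purification. The fallback sets out from 3 and reverses the order of events. The phenol is silylated first (HMDS, THF, reflux) to 3-bromo-4,5-bis(methoxymethoxy)-2-(trimethylsilyloxy)benzaldehyde F4. The dioxolane is then formed by aprotic silyl-transfer acetalisation (1,2-bis(trimethylsilyloxy)ethane, TMSOTf cat., CH2Cl2, −78 °C, pyridine quench). The sequence returns to the route at 5, which enters step 4 at the butyllithium stage.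

Further compounds
F1 | step 5 | 2-bromo-6-(1,3-dioxolan-2-yl)-3,4-bis(methoxymethoxy)phenyl trifluoromethanesulfonate | COCOc1cc(C2OCCO2)c(OS(=O)(=O)C(F)(F)F)c(Br)c1OCOC
F2 | step 5 | prenylzinc chloride (chloro(3-methylbut-2-enyl)zinc) | CC(C)=CC[Zn]Cl
F3 | step 12 | (2R)-2-[2,3-bis(3-methylbut-2-enyl)-4,5-bis(trimethylsilyloxy)phenyl]-7-(trimethylsilyloxy)chroman | CC(C)=CCc1c([C@H]2CCc3ccc(O[Si](C)(C)C)cc3O2)cc(O[Si](C)(C)C)c(O[Si](C)(C)C)c1CC=C(C)C
F4 | step 3 | 3-bromo-4,5-bis(methoxymethoxy)-2-(trimethylsilyloxy)benzaldehyde | COCOc1cc(C=O)c(O[Si](C)(C)C)c(Br)c1OCOC
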